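**Retrosynthetic overview**
1. Target 20 ⇐ O‑acetylation of ketol 19 ⇐ α‑ketol (acyloin) ring expansion of hydroxy aldehyde 18: the side‑chain‑bearing ring carbon shifts from the carbinol carbon to the formyl carbon, turning the cyclopentane into the 3‑hydroxycyclohexan‑2‑one.
2. 18 ⇐ diol 17 ⇐ Tamao unmasking and OH‑directed epoxidation of tertiary allylic alcohol 15; the tertiary OH first directs the epoxide cis to the side chain and then becomes the ring ketone.
3. 15 ⇐ angeloylation and hydroxymethyl‑anion addition (anti to the side chain) on enone 11.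
4. 11 ⇐ Ni‑catalysed stereoconvergent alkenylation (new) of rac‑bromo enone 8 (from 2‑methylcyclopent‑2‑enone 5) with the alkenylzinc from 4; 4 ⇐ cross‑metathesis ⇐ asymmetric allylboration of 2‑bromoacrolein 1.
5. Ring order: cyclopentene (bought, in 5) → oxirane (step 7) → cyclohexanone by one‑carbon ring expansion (step 9).

Assumption: the senses of asymmetric induction in steps 1 and 4 are as stated; if either is found reversed, the other catalyst or ligand enantiomer is used.

**Step 1**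
Reactants: 1 2-bromoprop-2-enal
Product: 3 (3S)-2-bromohexa-1,5-dien-3-ol, via pinacol borate ester 2 (not isolated)
Conditions: allyl‑B(pin) (1.2 equiv), (S)‑TRIP (5 mol %), toluene, −30 °C; aq. NaHCO3
Reagents that add atoms: allylboronic acid pinacol ester, C=CCB1OC(C)(C)C(C)(C)O1
Why: Chiral‑phosphoric‑acid‑catalysed allylboration through a closed chair transition state in which the (S)‑catalyst shields one aldehyde face sets C3 as S, and the vinyl bromide is untouched.

**Step 2**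
Reactants: 3 (3S)-2-bromohexa-1,5-dien-3-ol
Product: 4 (3S)-2-bromo-6-methylhepta-1,5-dien-3-ol
Conditions: 2‑methylbut‑2‑ene (excess), Grubbs II (3 mol %), CH2Cl2, 40 °C
Reagents that add atoms: 2-methylbut-2-ene, CC=C(C)C
Why: Olefin cross‑metathesis of the monosubstituted alkene with 2‑methylbut‑2‑ene gives the prenyl terminus, the electron‑poor 2‑bromo‑1,1‑disubstituted alkene being inert to the Ru carbene, and C3 is not affected.

**Step 3**
Reactants: 5 2-methylcyclopent-2-en-1-one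
Product: 8 rac-5-bromo-2-methylcyclopent-2-en-1-one, via lithium dienolate 6 (not isolated), via trimethylsilyl dienol ether 7 (not isolated)
Conditions: LDA, THF, −78 °C; TMSCl; then NBS, −78 → −40 °C
Reagents that add atoms: N-bromosuccinimide, O=C1CCC(=O)N1Br
Why: Kinetic α′‑deprotonation gives the cross‑conjugated dienolate, whose silyl dienol ether is brominated at C5 by NBS (α‑halogenation of a silyl enol ether) in the cold before any 1,5‑H shift; the product is deliberately racemic.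

**Step 4**
Reactants: 4 (3S)-2-bromo-6-methylhepta-1,5-dien-3-ol, 8 rac-5-bromo-2-methylcyclopent-2-en-1-one
Product: 11 (5S)-5-[(3S)-3-hydroxy-6-methylhepta-1,5-dien-2-yl]-2-methylcyclopent-2-en-1-one, via dilithio alkenyl alkoxide 9 (not isolated), via alkenylzinc chloride 10 (not isolated)
Conditions: 4, t‑BuLi (3.1 equiv), Et2O, −78 °C; ZnCl2, THF, −78 → 0 °C; then 8 (1.5 equiv), NiCl2·glyme (10 mol %), i‑Pr‑pybox (matched enantiomer, 13 mol %), DME/THF, −30 °C; aq. NH4Cl
Reagents that add atoms: none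
Why: Proposed new method: a stereoconvergent Ni/pybox‑catalysed Negishi alkenylation of a racemic cyclic α′‑bromo enone with a branched (1‑substituted) alkenylzinc that carries a lithium alkoxide, in which Ni(I) abstracts bromine from either enantiomer of 8 to give the same planar α‑keto radical, the chiral Ni(II)–alkenyl captures it and C–C reductive elimination from Ni(III) forms the ring–side‑chain bond and sets C5 (S) under catalyst control matched to the C3′ centre, the cold non‑basic medium preventing epimerisation of the new tertiary α‑centre and conjugation of the β,γ‑alkene; the closest known reaction type is the Ni‑catalysed enantioconvergent Negishi‑type arylation and alkenylation of racemic acyclic α‑bromo ketones with aryl‑zinc and alkenyl‑zirconium reagents.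

**Step 5**
Reactants: 11 (5S)-5-[(3S)-3-hydroxy-6-methylhepta-1,5-dien-2-yl]-2-methylcyclopent-2-en-1-one
Product: 12 (1R,5S)-1-{[dimethyl(propan-2-yloxy)silyl]methyl}-5-[(3S)-3-hydroxy-6-methylhepta-1,5-dien-2-yl]-2-methylcyclopent-2-en-1-ol
Conditions: (i‑PrO)Me2SiCH2MgCl (3 equiv), LaCl3·2LiCl (30 mol %), THF, −78 → −20 °C; aq. NH4Cl
Reagents that add atoms: [dimethyl(propan-2-yloxy)silyl]methylmagnesium chloride, CC(C)O[Si](C)(C)C[Mg]Cl
Why: Grignard 1,2‑addition of the Tamao hydroxymethyl‑anion equivalent (the lanthanum salt suppresses enolisation and 1,4‑addition) takes place on the carbonyl face anti to the C5 substituent, so the new tertiary hydroxyl is cis to the side chain (C1 R) while C5 is untouched.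

**Step 6**
Reactants: 12 (1R,5S)-1-{[dimethyl(propan-2-yloxy)silyl]methyl}-5-[(3S)-3-hydroxy-6-methylhepta-1,5-dien-2-yl]-2-methylcyclopent-2-en-1-ol, 13 (2Z)-2-methylbut-2-enoic acid (angelic acid)
Product: 15 (3S)-2-[(1S,2R)-2-{[dimethyl(propan-2-yloxy)silyl]methyl}-2-hydroxy-3-methylcyclopent-3-en-1-yl]-6-methylhepta-1,5-dien-3-yl (2Z)-2-methylbut-2-enoate, via mixed Yamaguchi anhydride 14 (not isolated)
Conditions: 13, 2,4,6‑Cl3C6H2COCl, Et3N, toluene, 0 °C; then 12 (crude), DMAP, 23 °C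
Reagents that add atoms: none
Why: Yamaguchi esterification through the mixed anhydride acylates only the secondary allylic hydroxyl at room temperature (the tertiary one is inert), conditions mild enough to keep the Z (angelate) geometry.

**Step 7**
Reactants: 15 (3S)-2-[(1S,2R)-2-{[dimethyl(propan-2-yloxy)silyl]methyl}-2-hydroxy-3-methylcyclopent-3-en-1-yl]-6-methylhepta-1,5-dien-3-yl (2Z)-2-methylbut-2-enoate
Product: 16 (3S)-2-[(1S,2R,3S,5S)-2-{[dimethyl(propan-2-yloxy)silyl]methyl}-2-hydroxy-1-methyl-6-oxabicyclo[3.1.0]hexan-3-yl]-6-methylhepta-1,5-dien-3-yl (2Z)-2-methylbut-2-enoate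
Conditions: VO(acac)2 (5 mol %), t‑BuOOH (1.3 equiv), CH2Cl2, 0 °C
Reagents that add atoms: tert-butyl hydroperoxide, CC(C)(C)OO
Why: Vanadium‑catalysed hydroxyl‑directed epoxidation of the tertiary allylic alcohol delivers oxygen syn to the OH and hence cis to the side chain (sets both oxirane carbons), while the side‑chain alkenes, which have no free allylic hydroxyl, react far more slowly.

**Step 8**
Reactants: 16 (3S)-2-[(1S,2R,3S,5S)-2-{[dimethyl(propan-2-yloxy)silyl]methyl}-2-hydroxy-1-methyl-6-oxabicyclo[3.1.0]hexan-3-yl]-6-methylhepta-1,5-dien-3-yl (2Z)-2-methylbut-2-enoate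
Product: 17 (3S)-2-[(1S,2S,3S,5S)-2-hydroxy-2-(hydroxymethyl)-1-methyl-6-oxabicyclo[3.1.0]hexan-3-yl]-6-methylhepta-1,5-dien-3-yl (2Z)-2-methylbut-2-enoate
Conditions: 30 % H2O2, KF, KHCO3, THF/MeOH, 23 °C
Reagents that add atoms: hydrogen peroxide, OO
Why: Tamao–Fleming oxidation converts the C–Si bond into C–OH under buffered fluoride/peroxide conditions that leave oxirane, esters and alkenes intact, and no stereocentre is involved.

**Step 9**
Reactants: 17 (3S)-2-[(1S,2S,3S,5S)-2-hydroxy-2-(hydroxymethyl)-1-methyl-6-oxabicyclo[3.1.0]hexan-3-yl]-6-methylhepta-1,5-dien-3-yl (2Z)-2-methylbut-2-enoate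
Product: 19 (3S)-2-[(1S,3S,4S,6S)-3-hydroxy-1-methyl-2-oxo-7-oxabicyclo[4.1.0]heptan-4-yl]-6-methylhepta-1,5-dien-3-yl (2Z)-2-methylbut-2-enoate, via hydroxy aldehyde 18 (not isolated)
Conditions: IBX, DMSO, 23 °C; filter, NaHCO3 wash; then DBU (20 mol %), toluene, 0 → 23 °C
Reagents that add atoms: none
Why: IBX oxidises the primary alcohol of the 1,2‑diol without glycol cleavage and the resulting tertiary α‑hydroxy aldehyde undergoes base‑induced α‑ketol (acyloin) rearrangement, the allylic ring carbon that bears the side chain (not the oxirane carbon) shifting with retention to the formyl carbon to expand the cyclopentane to the cyclohexanone, the open dipole‑opposed transition state and enolate equilibration both favouring the diequatorial 3,4‑trans ketol (C3 S).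

**Step 10**
Reactants: 19 (3S)-2-[(1S,3S,4S,6S)-3-hydroxy-1-methyl-2-oxo-7-oxabicyclo[4.1.0]heptan-4-yl]-6-methylhepta-1,5-dien-3-yl (2Z)-2-methylbut-2-enoate
Product: 20 (3S)-2-[(1S,3S,4S,6S)-3-(acetyloxy)-1-methyl-2-oxo-7-oxabicyclo[4.1.0]heptan-4-yl]-6-methylhepta-1,5-dien-3-yl (2Z)-2-methylbut-2-enoate
Conditions: Ac2O, pyridine, DMAP (cat.), CH2Cl2, 0 °C
Reagents that add atoms: acetic anhydride, CC(=O)OC(C)=O
Why: DMAP‑catalysed O‑acetylation of the α‑ketol under mild conditions leaves every stereocentre in place (the trans acetate is also the more stable C3 epimer).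

**Compound list**
1 | 2-bromoprop-2-enal (2-bromoacrolein) | C=C(Br)C=O | starting material
2 | 2-{[(3S)-2-bromohexa-1,5-dien-3-yl]oxy}-4,4,5,5-tetramethyl-1,3,2-dioxaborolane | C=C(Br)[C@H](CC=C)OB1OC(C)(C)C(C)(C)O1 | intermediate
3 | (3S)-2-bromohexa-1,5-dien-3-ol | C=C(Br)[C@H](CC=C)O | intermediate
4 | (3S)-2-bromo-6-methylhepta-1,5-dien-3-ol | C=C(Br)[C@H](CC=C(C)C)O | intermediate
5 | 2-methylcyclopent-2-en-1-one | CC1=CCCC1=O | starting material
6 | lithium 5-methylcyclopenta-1,4-dien-1-olate | [Li]OC1=CCC=C1C | intermediate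
7 | trimethyl[(5-methylcyclopenta-1,4-dien-1-yl)oxy]silane | CC1=CCC=C1O[Si](C)(C)C | intermediate
8 | rac-5-bromo-2-methylcyclopent-2-en-1-one | CC1=CCC(Br)C1=O | intermediate
9 | dilithio species of 4 (lithium (3S)-2-lithio-6-methylhepta-1,5-dien-3-olate) | [Li]C(=C)[C@H](CC=C(C)C)O[Li] | intermediate
10 | alkenylzinc chloride of 4 (lithium (3S)-2-(chlorozincio)-6-methylhepta-1,5-dien-3-olate) | Cl[Zn]C(=C)[C@H](CC=C(C)C)O[Li] | intermediate
11 | (5S)-5-[(3S)-3-hydroxy-6-methylhepta-1,5-dien-2-yl]-2-methylcyclopent-2-en-1-one | C=C([C@H](CC=C(C)C)O)[C@@H]1CC=C(C)C1=O | intermediate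
12 | (1R,5S)-1-{[dimethyl(propan-2-yloxy)silyl]methyl}-5-[(3S)-3-hydroxy-6-methylhepta-1,5-dien-2-yl]-2-methylcyclopent-2-en-1-ol (tertiary OH cis to the side chain) | C=C([C@H](CC=C(C)C)O)[C@@H]1CC=C(C)[C@@]1(O)C[Si](C)(C)OC(C)C | intermediate
13 | (2Z)-2-methylbut-2-enoic acid (angelic acid) | OC(=O)/C(C)=C\C | starting material
14 | (2Z)-2-methylbut-2-enoic 2,4,6-trichlorobenzoic anhydride | Clc1cc(Cl)c(C(=O)OC(=O)/C(C)=C\C)c(Cl)c1 | intermediate
15 | (3S)-2-[(1S,2R)-2-{[dimethyl(propan-2-yloxy)silyl]methyl}-2-hydroxy-3-methylcyclopent-3-en-1-yl]-6-methylhepta-1,5-dien-3-yl (2Z)-2-methylbut-2-enoate | C=C([C@H](CC=C(C)C)OC(=O)/C(C)=C\C)[C@@H]1CC=C(C)[C@@]1(O)C[Si](C)(C)OC(C)C | intermediate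
16 | (3S)-2-[(1S,2R,3S,5S)-2-{[dimethyl(propan-2-yloxy)silyl]methyl}-2-hydroxy-1-methyl-6-oxabicyclo[3.1.0]hexan-3-yl]-6-methylhepta-1,5-dien-3-yl (2Z)-2-methylbut-2-enoate (oxirane O, tertiary OH and side chain all cis) | C=C([C@H](CC=C(C)C)OC(=O)/C(C)=C\C)[C@@H]1C[C@@H]2O[C@]2(C)[C@@]1(O)C[Si](C)(C)OC(C)C | intermediate
17 | (3S)-2-[(1S,2S,3S,5S)-2-hydroxy-2-(hydroxymethyl)-1-methyl-6-oxabicyclo[3.1.0]hexan-3-yl]-6-methylhepta-1,5-dien-3-yl (2Z)-2-methylbut-2-enoate | C=C([C@H](CC=C(C)C)OC(=O)/C(C)=C\C)[C@@H]1C[C@@H]2O[C@]2(C)[C@@]1(O)CO | intermediate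
18 | (3S)-2-[(1S,2R,3S,5S)-2-formyl-2-hydroxy-1-methyl-6-oxabicyclo[3.1.0]hexan-3-yl]-6-methylhepta-1,5-dien-3-yl (2Z)-2-methylbut-2-enoate | C=C([C@H](CC=C(C)C)OC(=O)/C(C)=C\C)[C@@H]1C[C@@H]2O[C@]2(C)[C@@]1(O)C=O | intermediate
19 | (3S)-2-[(1S,3S,4S,6S)-3-hydroxy-1-methyl-2-oxo-7-oxabicyclo[4.1.0]heptan-4-yl]-6-methylhepta-1,5-dien-3-yl (2Z)-2-methylbut-2-enoate | C=C([C@H](CC=C(C)C)OC(=O)/C(C)=C\C)[C@@H]1C[C@@H]2O[C@]2(C)C(=O)[C@H]1O | intermediate
20 | (3S)-2-[(1S,3S,4S,6S)-3-(acetyloxy)-1-methyl-2-oxo-7-oxabicyclo[4.1.0]heptan-4-yl]-6-methylhepta-1,5-dien-3-yl (2Z)-2-methylbut-2-enoate (CNP0150645.2) | C=C([C@H](CC=C(C)C)OC(=O)/C(C)=C\C)[C@@H]1C[C@@H]2O[C@]2(C)C(=O)[C@H]1OC(C)=O | target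

**Totals**
Total step count: 10. Longest linear sequence: 9 steps (1 → 3 → 4 → 11 → 12 → 15 → 16 → 17 → 19 → 20; steps 1, 2, 4–10).

**Three steps most likely to fail**

Step 4 (the proposed new Ni coupling; risks are low ee/dr at C5, epimerisation or conjugation of 11, and reduction or elimination of 8). The fallback uses known chemistry, sets out from 5 and 4 and comes back at 11. Mn(OAc)3‑mediated α′‑acetoxylation of 5 gives rac-5-acetoxy-2-methylcyclopent-2-en-1-one F1. Lipase‑catalysed kinetic resolution (enantioselective hydrolysis, the S series being taken on) gives (5S)-5-hydroxy-2-methylcyclopent-2-en-1-one F2, and MsCl/Et3N gives (5S)-5-(methanesulfonyloxy)-2-methylcyclopent-2-en-1-one F3. CeCl3‑mediated 1,2‑addition of the alkenyllithium 9 (from 4) anti to the mesylate gives the β‑mesyloxy carbinol (1S,2S)-2-hydroxy-2-[(3S)-3-hydroxy-6-methylhepta-1,5-dien-2-yl]-3-methylcyclopent-3-en-1-yl methanesulfonate F4. Et3Al in CH2Cl2 at −78 °C then induces the stereospecific pinacol‑type 1,2‑shift of the alkenyl group to C5 with inversion and loss of mesylate, which gives 11 with the same (5S) configuration.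

Step 9 (the ring expansion; risks are oxirane opening, formyl migration, retro reactions of the hydroxy aldehyde, or a poor trans:cis ratio at C3). The fallback sets out from 17 and comes back at 19. NaIO4 cleaves the diol to the cis‑epoxy ketone (3S)-6-methyl-2-[(1S,3S,5S)-1-methyl-2-oxo-6-oxabicyclo[3.1.0]hexan-3-yl]hepta-1,5-dien-3-yl (2Z)-2-methylbut-2-enoate F6, the hydroxymethyl group having served only to direct the epoxidation. Lewis‑acid‑catalysed homologation with TMSCHN2 (the side‑chain‑bearing carbon migrates, the oxirane carbon does not) followed by 1,3‑Brook shift gives the ring‑expanded silyl enol ether (3S)-6-methyl-2-[(1S,4R,6S)-1-methyl-2-(trimethylsilyloxy)-7-oxabicyclo[4.1.0]hept-2-en-4-yl]hepta-1,5-dien-3-yl (2Z)-2-methylbut-2-enoate F7. Rubottom oxidation with DMDO at −78 °C, anti to the neighbouring side chain, gives the silyloxy ketone (3S)-6-methyl-2-[(1S,3S,4S,6S)-1-methyl-2-oxo-3-(trimethylsilyloxy)-7-oxabicyclo[4.1.0]heptan-4-yl]hepta-1,5-dien-3-yl (2Z)-2-methylbut-2-enoate F8, and mild acidic methanolysis gives 19.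

Step 6 (risks are Z → E isomerisation of the angelate to the tiglate during acyl transfer, or silyl exchange with the free secondary OH). The fallback sets out from 12 and comes back at 15. DCC/DMAP acylation with 2-(diphenoxyphosphoryl)propanoic acid gives (3S)-2-[(1S,2R)-2-{[dimethyl(propan-2-yloxy)silyl]methyl}-2-hydroxy-3-methylcyclopent-3-en-1-yl]-6-methylhepta-1,5-dien-3-yl 2-(diphenoxyphosphoryl)propanoate F5. Ando‑type Z‑selective Horner–Wadsworth–Emmons olefination with acetaldehyde (NaI, DBU, THF, −78 → 0 °C) then builds the (Z)‑2‑methylbut‑2‑enoate in place and gives 15.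

**Further compounds**
F1 | step 4 | rac-5-acetoxy-2-methylcyclopent-2-en-1-one | CC1=CCC(OC(C)=O)C1=O
F2 | step 4 | (5S)-5-hydroxy-2-methylcyclopent-2-en-1-one | CC1=CC[C@H](O)C1=O
F3 | step 4 | (5S)-5-(methanesulfonyloxy)-2-methylcyclopent-2-en-1-one | CC1=CC[C@H](OS(C)(=O)=O)C1=O
F4 | step 4 | (1S,2S)-2-hydroxy-2-[(3S)-3-hydroxy-6-methylhepta-1,5-dien-2-yl]-3-methylcyclopent-3-en-1-yl methanesulfonate | C=C([C@H](CC=C(C)C)O)[C@@]1(O)C(C)=CC[C@@H]1OS(C)(=O)=O
F5 | step 6 | (3S)-2-[(1S,2R)-2-{[dimethyl(propan-2-yloxy)silyl]methyl}-2-hydroxy-3-methylcyclopent-3-en-1-yl]-6-methylhepta-1,5-dien-3-yl 2-(diphenoxyphosphoryl)propanoate | C=C([C@H](CC=C(C)C)OC(=O)C(C)P(=O)(Oc1ccccc1)Oc1ccccc1)[C@@H]1CC=C(C)[C@@]1(O)C[Si](C)(C)OC(C)C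
F6 | step 9 | (3S)-6-methyl-2-[(1S,3S,5S)-1-methyl-2-oxo-6-oxabicyclo[3.1.0]hexan-3-yl]hepta-1,5-dien-3-yl (2Z)-2-methylbut-2-enoate | C=C([C@H](CC=C(C)C)OC(=O)/C(C)=C\C)[C@@H]1C[C@@H]2O[C@]2(C)C1=O
F7 | step 9 | (3S)-6-methyl-2-[(1S,4R,6S)-1-methyl-2-(trimethylsilyloxy)-7-oxabicyclo[4.1.0]hept-2-en-4-yl]hepta-1,5-dien-3-yl (2Z)-2-methylbut-2-enoate | C=C([C@H](CC=C(C)C)OC(=O)/C(C)=C\C)[C@@H]1C[C@@H]2O[C@]2(C)C(O[Si](C)(C)C)=C1
F8 | step 9 | (3S)-6-methyl-2-[(1S,3S,4S,6S)-1-methyl-2-oxo-3-(trimethylsilyloxy)-7-oxabicyclo[4.1.0]heptan-4-yl]hepta-1,5-dien-3-yl (2Z)-2-methylbut-2-enoate | C=C([C@H](CC=C(C)C)OC(=O)/C(C)=C\C)[C@@H]1C[C@@H]2O[C@]2(C)C(=O)[C@H]1O[Si](C)(C)C
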